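**Strategy.** In the target the carboxyl carbon sits one carbon beyond a CH2 on the diaryl methine at C8 of ring A, ortho to the C7 oxygen. A palladium-catalysed asymmetric cyclocarbonylation therefore inserts CO between the terminal CH2 of a 1,1-diarylethene and O7–H. In one operation it forms the CH2–C(=O) and O7–C(=O) bonds, a six-membered lactone fused at C7–C8, and the (R) benzylic centre. Its precursor is 5,7-dihydroxy-2,3-dimethyl-8-(1-phenylvinyl)chromone. Afterwards the lactone is opened with O7-methylation, C6 is prenylated through an iodide, and a final CuH reduction sets the cis-2,3-dimethylchromanone.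

Key step: step 6

Assumption: chromone numbering is used and ring A is the benzene ring; the DTBM-SEGPHOS configurations in steps 6 and 11 are assigned by analogy, and the mirror-image ligand would be used if the facial sense on these substrates proved opposite.

**Step 1**
Reactants: 1 2',4',6'-trihydroxypropiophenone; 2 acetic anhydride
Product: 4 5,7-dihydroxy-2,3-dimethylchromone, via 5,7-diacetoxy-2,3-dimethylchromone 3 (not isolated)
Conditions: Ac2O, NaOAc, 170 °C; then HCl (cat.), MeOH, reflux
Reagents that add atoms: acetic anhydride (2), CC(=O)OC(C)=O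
Why: Kostanecki–Robinson reaction, in which an O-acetyl group is transferred to the ketone α-carbon and cyclodehydration closes the 2,3-dimethylchromone (the α-methyl group blocks 3-acylation), followed by acid methanolysis of the two aryl acetates.

**Step 2**
Reactants: 4 5,7-dihydroxy-2,3-dimethylchromone
Product: 5 5,7-bis(methoxymethoxy)-2,3-dimethylchromone
Conditions: NaH, MOMCl, DMF, 0 °C → rt
Reagents that add atoms: chloromethyl methyl ether, COCCl
Why: Williamson-type O-alkylation (MOM protection), with NaH needed for the hydrogen-bonded 5-OH; capping both phenols is what later steers iodination to C8.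

**Step 3**
Reactants: 5 5,7-bis(methoxymethoxy)-2,3-dimethylchromone
Product: 6 8-iodo-5,7-bis(methoxymethoxy)-2,3-dimethylchromone
Conditions: NIS, DMF, rt → 50 °C, dark
Reagents that add atoms: N-iodosuccinimide, O=C1CCC(=O)N1I
Why: Electrophilic aromatic iodination, which on 5,7-dialkoxychromones with O5 alkylated should go to C8 and not to C6 (crowded between two alkoxy groups), under neutral conditions that spare the acetals; the site would be confirmed by HMBC/NOE.

**Step 4**
Reactants: 6 8-iodo-5,7-bis(methoxymethoxy)-2,3-dimethylchromone; 7 1-phenylvinylboronic acid pinacol ester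
Product: 8 5,7-bis(methoxymethoxy)-2,3-dimethyl-8-(1-phenylvinyl)chromone
Conditions: Pd(OAc)2, SPhos, K3PO4, toluene/H2O, 90 °C
Reagents that add atoms: 1-phenylvinylboronic acid pinacol ester (7), C=C(B1OC(C)(C)C(C)(C)O1)c1ccccc1
Why: Suzuki–Miyaura coupling, with the bulky electron-rich biarylphosphine chosen for the di-ortho-substituted aryl iodide and the α-substituted vinylboronate; acetals and chromone tolerate aqueous phosphate.

**Step 5**
Reactants: 8 5,7-bis(methoxymethoxy)-2,3-dimethyl-8-(1-phenylvinyl)chromone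
Product: 9 5,7-dihydroxy-2,3-dimethyl-8-(1-phenylvinyl)chromone
Conditions: HCl (cat.), MeOH/THF, 40 °C
Reagents that add atoms: none
Why: Acid-catalysed acetal cleavage (transacetalisation of the MOM groups to methanol); the alkene should survive dilute acid because the chromone carbonyl reduces the donor strength of the ring oxygens and the hindered aryl group is twisted out of conjugation.

**Step 6**
Reactants: 9 5,7-dihydroxy-2,3-dimethyl-8-(1-phenylvinyl)chromone; 10 carbon monoxide
Product: 11 (10R)-5-hydroxy-2,3-dimethyl-10-phenyl-9,10-dihydro-4H,8H-pyrano[2,3-f]chromene-4,8-dione (4-phenyl-3,4-dihydrocoumarin fused at C7–C8 of the chromone)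
Conditions: Pd(OAc)2 (5 mol %), (R)-DTBM-SEGPHOS (6 mol %), TsOH·H2O (10 mol %), CO (20 bar), toluene, 70 °C
Reagents that add atoms: carbon monoxide (10), [C-]#[O+]
Why: A cationic diphosphine palladium hydride, formed from Pd(OAc)2, the ligand and TsOH under CO, adds across the 1,1-diarylethene with H going to the diaryl carbon and palladium to the terminal CH2; CO then inserts into the Pd–CH2 bond and the ortho O7–H attacks the acyl carbon, releasing the lactone and regenerating the hydride. The closest known reaction type is the palladium-catalysed asymmetric intramolecular hydroesterification of 2-(1-arylvinyl)phenols to 4-aryl-3,4-dihydrocoumarins. The single new ring, the six-membered lactone, closes by 6-exo-trig attack of O7 on the acyl–palladium carbon. The benzylic stereocentre is set in the hydropalladation under ligand control, the chiral pocket selecting the alkene face by distinguishing the flat phenyl group from the di-ortho-substituted chromone ring. The step needs anti-Markovnikov addition and acylation of O7 only: the 1,1-disubstitution keeps palladium off the crowded diaryl carbon, O5 is para to C8 and hydrogen-bonded to C4=O so it cannot reach the acyl group, and the tetrasubstituted electron-poor C2=C3 bond is inert to the hydride.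

**Step 7**
Reactants: 11 (10R)-lactone
Product: 13 methyl (3R)-3-(5-hydroxy-7-methoxy-2,3-dimethyl-4-oxo-4H-chromen-8-yl)-3-phenylpropanoate, via ring-opened hydroxy ester 12 (not isolated)
Conditions: K2CO3, MeOH/acetone (1:4), rt; then MeI, 40 °C
Reagents that add atoms: methanol, CO; methyl iodide, CI
Why: Base-mediated methanolysis of the aryl ester (lactone) followed in the same flask by Williamson O-methylation of the acidic 7-phenoxide, which makes the opening irreversible; the chelated 5-OH is not alkylated under these mild conditions and the stereocentre, β to the ester, is untouched.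

**Step 8**
Reactants: 13 methyl (3R)-3-(5-hydroxy-7-methoxy-2,3-dimethyl-4-oxo-4H-chromen-8-yl)-3-phenylpropanoate
Product: 14 methyl (3R)-3-(5-hydroxy-6-iodo-7-methoxy-2,3-dimethyl-4-oxo-4H-chromen-8-yl)-3-phenylpropanoate
Conditions: NIS, CH2Cl2, 0 °C → rt
Reagents that add atoms: N-iodosuccinimide, O=C1CCC(=O)N1I
Why: Electrophilic aromatic iodination ortho to the free 5-OH at C6, the only unsubstituted position of ring A.

**Step 9**
Reactants: 14 methyl (3R)-3-(5-hydroxy-6-iodo-7-methoxy-2,3-dimethyl-4-oxo-4H-chromen-8-yl)-3-phenylpropanoate; 15 3-methylbut-2-enylboronic acid pinacol ester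
Product: 16 methyl (3R)-3-[5-hydroxy-7-methoxy-2,3-dimethyl-6-(3-methylbut-2-en-1-yl)-4-oxo-4H-chromen-8-yl]-3-phenylpropanoate
Conditions: PdCl2(IPent)(3-chloropyridine) (3 mol %; IPent = 1,3-bis[2,6-di(pentan-3-yl)phenyl]imidazol-2-ylidene), K3PO4, THF/H2O, 60 °C
Reagents that add atoms: 3-methylbut-2-enylboronic acid pinacol ester (15), CC(C)=CCB1OC(C)(C)C(C)(C)O1
Why: Suzuki–Miyaura coupling of a prenylboronate, in which a very bulky carbene ligand on palladium is known to favour reductive elimination at the unsubstituted allyl terminus and so should give the linear prenyl arene instead of the 1,1-dimethylallyl isomer.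

**Step 10**
Reactants: 16 methyl (3R)-3-[5-hydroxy-7-methoxy-2,3-dimethyl-6-(3-methylbut-2-en-1-yl)-4-oxo-4H-chromen-8-yl]-3-phenylpropanoate
Product: 17 (3R)-3-[5-hydroxy-7-methoxy-2,3-dimethyl-6-(3-methylbut-2-en-1-yl)-4-oxo-4H-chromen-8-yl]-3-phenylpropanoic acid
Conditions: LiOH·H2O, THF/MeOH/H2O, rt; then 1 M HCl
Reagents that add atoms: lithium hydroxide, [Li+].[OH-]
Why: Ester saponification carried out at the chromone stage, where no base-labile stereocentre exists (the benzylic centre is β to the carboxyl group and not enolisable).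

**Step 11**
Reactants: 17 (3R)-3-[5-hydroxy-7-methoxy-2,3-dimethyl-6-(3-methylbut-2-en-1-yl)-4-oxo-4H-chromen-8-yl]-3-phenylpropanoic acid
Product: 20 (3R)-3-[(2S,3R)-5-hydroxy-7-methoxy-2,3-dimethyl-6-(3-methylbut-2-en-1-yl)-4-oxo-3,4-dihydro-2H-chromen-8-yl]-3-phenylpropanoic acid (target; 2,3-cis), via silyl ester 18 (not isolated), via silyl enol ether 19 (not isolated)
Conditions: Cu(OAc)2·H2O (5 mol %), (R)-DTBM-SEGPHOS (5.5 mol %), (EtO)2MeSiH (4 equiv), toluene/THF, 0 °C → rt; then pH 4 citrate buffer, THF, 0 °C
Reagents that add atoms: none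
Why: Copper hydride-catalysed asymmetric conjugate reduction of a chromone, in which the acid is first masked in the flask as its silyl ester by dehydrogenative silylation, the ligand-bound copper hydride delivers hydride to C2 on the face giving 2S (catalyst control), and kinetic protonation of the silyl enol ether at C3 anti to the pseudo-axial C2 methyl group gives the cis (3R) centre; the trisubstituted prenyl alkene is inert to copper hydride and the buffered work-up avoids epimerisation to the trans isomer.

**Compound list**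

1 | 2',4',6'-trihydroxypropiophenone | CCC(=O)c1c(O)cc(O)cc1O | starting material
2 | acetic anhydride | CC(=O)OC(C)=O | starting material
3 | 5,7-diacetoxy-2,3-dimethylchromone | CC1=C(C)C(=O)c2c(OC(C)=O)cc(OC(C)=O)cc2O1 | intermediate (not isolated)
4 | 5,7-dihydroxy-2,3-dimethylchromone | CC1=C(C)C(=O)c2c(O)cc(O)cc2O1 | intermediate
5 | 5,7-bis(methoxymethoxy)-2,3-dimethylchromone | CC1=C(C)C(=O)c2c(OCOC)cc(OCOC)cc2O1 | intermediate
6 | 8-iodo-5,7-bis(methoxymethoxy)-2,3-dimethylchromone | CC1=C(C)C(=O)c2c(OCOC)cc(OCOC)c(I)c2O1 | intermediate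
7 | 1-phenylvinylboronic acid pinacol ester | C=C(B1OC(C)(C)C(C)(C)O1)c1ccccc1 | starting material
8 | 5,7-bis(methoxymethoxy)-2,3-dimethyl-8-(1-phenylvinyl)chromone | CC1=C(C)C(=O)c2c(OCOC)cc(OCOC)c(C(=C)c3ccccc3)c2O1 | intermediate
9 | 5,7-dihydroxy-2,3-dimethyl-8-(1-phenylvinyl)chromone | CC1=C(C)C(=O)c2c(O)cc(O)c(C(=C)c3ccccc3)c2O1 | intermediate
10 | carbon monoxide | [C-]#[O+] | starting material
11 | (10R)-5-hydroxy-2,3-dimethyl-10-phenyl-9,10-dihydro-4H,8H-pyrano[2,3-f]chromene-4,8-dione | O=C1C[C@H](c2ccccc2)c2c(O1)cc(O)c1c2OC(C)=C(C)C1=O | intermediate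
12 | methyl (3R)-3-(5,7-dihydroxy-2,3-dimethyl-4-oxo-4H-chromen-8-yl)-3-phenylpropanoate (present as its 7-phenoxide) | COC(=O)C[C@H](c1ccccc1)c1c(O)cc(O)c2c1OC(C)=C(C)C2=O | intermediate (not isolated)
13 | methyl (3R)-3-(5-hydroxy-7-methoxy-2,3-dimethyl-4-oxo-4H-chromen-8-yl)-3-phenylpropanoate | COC(=O)C[C@H](c1ccccc1)c1c(OC)cc(O)c2c1OC(C)=C(C)C2=O | intermediate
14 | methyl (3R)-3-(5-hydroxy-6-iodo-7-methoxy-2,3-dimethyl-4-oxo-4H-chromen-8-yl)-3-phenylpropanoate | COC(=O)C[C@H](c1ccccc1)c1c(OC)c(I)c(O)c2c1OC(C)=C(C)C2=O | intermediate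
15 | 3-methylbut-2-enylboronic acid pinacol ester | CC(C)=CCB1OC(C)(C)C(C)(C)O1 | starting material
16 | methyl (3R)-3-[5-hydroxy-7-methoxy-2,3-dimethyl-6-(3-methylbut-2-en-1-yl)-4-oxo-4H-chromen-8-yl]-3-phenylpropanoate | COC(=O)C[C@H](c1ccccc1)c1c(OC)c(CC=C(C)C)c(O)c2c1OC(C)=C(C)C2=O | intermediate
17 | (3R)-3-[5-hydroxy-7-methoxy-2,3-dimethyl-6-(3-methylbut-2-en-1-yl)-4-oxo-4H-chromen-8-yl]-3-phenylpropanoic acid | OC(=O)C[C@H](c1ccccc1)c1c(OC)c(CC=C(C)C)c(O)c2c1OC(C)=C(C)C2=O | intermediate
18 | diethoxy(methyl)silyl ester of acid 17 | CCO[Si](C)(OCC)OC(=O)C[C@H](c1ccccc1)c1c(OC)c(CC=C(C)C)c(O)c2c1OC(C)=C(C)C2=O | intermediate (not isolated)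
19 | (2S)-4-silyloxy-2H-chromene (silyl enol ether at O4) of silyl ester 18, benzylic centre R | CCO[Si](C)(OCC)OC(=O)C[C@H](c1ccccc1)c1c(OC)c(CC=C(C)C)c(O)c2c1O[C@@H](C)C(C)=C2O[Si](C)(OCC)OCC | intermediate (not isolated)
20 | (3R)-3-[(2S,3R)-5-hydroxy-7-methoxy-2,3-dimethyl-6-(3-methylbut-2-en-1-yl)-4-oxo-3,4-dihydro-2H-chromen-8-yl]-3-phenylpropanoic acid | COc1c(CC=C(C)C)c(O)c2c(c1[C@H](CC(=O)O)c1ccccc1)O[C@@H](C)[C@@H](C)C2=O | target

**Step count and risks**

Total step count: 11. Longest linear sequence: 11 steps (1 to 20); compounds 2, 7, 10 and 15 enter as purchased partners.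

Steps most likely to fail:

Step 6. The hydropalladation may take the wrong regiochemistry or discriminate the faces poorly on this strongly twisted, electron-rich alkene, or the alkene may oligomerise under the acid co-catalyst before carbonylation. The fallback sets out from iodide 6 and returns at lactone 11. Heck reaction of 6 with methyl acrylate (Pd(OAc)2, Bu4NCl, NaHCO3, DMF, 80 °C) would give methyl (2E)-3-[5,7-bis(methoxymethoxy)-2,3-dimethyl-4-oxo-4H-chromen-8-yl]prop-2-enoate F1. Acetal cleavage (HCl, MeOH) would free methyl (2E)-3-(5,7-dihydroxy-2,3-dimethyl-4-oxo-4H-chromen-8-yl)prop-2-enoate F2. Irradiation at 365 nm should isomerise the alkene to Z, which lactonises onto O7 to the coumarin 5-hydroxy-2,3-dimethyl-4H,8H-pyrano[2,3-f]chromene-4,8-dione F3. A rhodium-catalysed asymmetric 1,4-addition of phenylboronic acid (Rh(acac)(C2H4)2, (R)-SEGPHOS, dioxane/H2O, 60 °C; Hayashi–Miyaura reaction) would then place phenyl on the benzylic carbon and give 11.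

Step 11. Hydride transfer to the fully substituted vinylogous ester may be slow, the ligand may not override the bias of the nearby benzylic centre at C2, or the cis relationship may erode during work-up. The fallback sets out from acid 17 and returns at target 20. Conjugate reduction with LiBH(s-Bu)3 (excess to cover the acid and phenol protons, THF, −78 °C) and quenching with AcOH at −78 °C (kinetic protonation, cis) should give 20 together with its ring diastereomer (3R)-3-[(2R,3S)-5-hydroxy-7-methoxy-2,3-dimethyl-6-(3-methylbut-2-en-1-yl)-4-oxo-3,4-dihydro-2H-chromen-8-yl]-3-phenylpropanoic acid F4. Because the benzylic centre is fixed, the two are diastereomers and would be separated by preparative HPLC.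

Step 9. Coupling may occur through the substituted allyl terminus, giving the 1,1-dimethylallyl isomer, or the crowded C6 iodide may undergo protodeiodination. The fallback sets out from iodide 14 and returns at ester 16. Suzuki–Miyaura coupling with allylboronic acid pinacol ester (Pd(dppf)Cl2, K2CO3, dioxane/H2O, 80 °C), which has no regiochemical ambiguity, would give methyl (3R)-3-[5-hydroxy-7-methoxy-2,3-dimethyl-4-oxo-6-(prop-2-en-1-yl)-4H-chromen-8-yl]-3-phenylpropanoate F5. Cross-metathesis with 2-methylbut-2-ene (second-generation Grubbs catalyst, CH2Cl2, 40 °C) would then convert allyl into prenyl and give 16.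

**Further compounds**

F1 | step 6 | methyl (2E)-3-[5,7-bis(methoxymethoxy)-2,3-dimethyl-4-oxo-4H-chromen-8-yl]prop-2-enoate | COC(=O)/C=C/c1c(OCOC)cc(OCOC)c2c1OC(C)=C(C)C2=O
F2 | step 6 | methyl (2E)-3-(5,7-dihydroxy-2,3-dimethyl-4-oxo-4H-chromen-8-yl)prop-2-enoate | COC(=O)/C=C/c1c(O)cc(O)c2c1OC(C)=C(C)C2=O
F3 | step 6 | 5-hydroxy-2,3-dimethyl-4H,8H-pyrano[2,3-f]chromene-4,8-dione | O=C1C=Cc2c(O1)cc(O)c1c2OC(C)=C(C)C1=O
F4 | step 11 | (3R)-3-[(2R,3S)-5-hydroxy-7-methoxy-2,3-dimethyl-6-(3-methylbut-2-en-1-yl)-4-oxo-3,4-dihydro-2H-chromen-8-yl]-3-phenylpropanoic acid | OC(=O)C[C@H](c1ccccc1)c1c(OC)c(CC=C(C)C)c(O)c2c1O[C@H](C)[C@H](C)C2=O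
F5 | step 9 | methyl (3R)-3-[5-hydroxy-7-methoxy-2,3-dimethyl-4-oxo-6-(prop-2-en-1-yl)-4H-chromen-8-yl]-3-phenylpropanoate | COC(=O)C[C@H](c1ccccc1)c1c(OC)c(CC=C)c(O)c2c1OC(C)=C(C)C2=O
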